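1. The south-west run leaves 15.3% of its charge as neither substrate nor target at 6.00 min. The west run, at the same time, leaves 43.8%, which is more. So a side path uses substrate, and I assume it needs no enzyme.

the same everywhere: enzyme 0.02 mol%

| run | substrate | remark |
|---|---|---|
| south-west | 5 mM | run made earlier |
| west | 20 mM | run made earlier |
| flask | 10 mM |  |

- south-west (time / min: target / %, substrate / %): 0.417: 2.7, 92.6; 1.33: 16.7, 76.8; 2.50: 27.4, 65.0; 4.00: 35.2, 49.0; 5.00: 39.7, 46.1; 6.00: 46.9, 37.8
- west (time / min: target / %, substrate / %): 0.417: 4.7, 87.3; 1.33: 9.1, 65.8; 2.50: 16.9, 51.0; 4.00: 23.5, 36.7; 5.00: 27.2, 30.6; 6.00: 29.9, 26.3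

(scatter of a reading: 1 percentage point)

1. apparent order in enzyme when 50% of the substrate are converted (percent change of the rate of making target for one percent more enzyme charged)



2. I compare target made with substrate used, near 50% conversion. South-west reads 0.690 at 4.00 min, and west reads 0.345 at 2.50 min. The flask's charge lies midway between theirs on a log scale. So I take the mean as its target share, the target made per substrate used, 0.518. This is the selectivity, and it is a reading with scatter.

3. Now I draw the order against conversion. I assume enzyme is lost when enzyme meets enzyme, so more enzyme also dies sooner. The order starts at one, since at the start no enzyme has been lost.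

4. I solve one end. Substrate used by the enzyme path runs on a clock that scales with enzyme, so that part keeps the order at one.

5. I solve the other end. Substrate used by the side path runs on a clock that ignores enzyme, so that part carries the order down to the fraction of enzyme still working.

6. I join them, weighting each end by its share. As the fraction still working falls towards zero, the order falls towards a floor equal to the target share, 0.518. The readings do not show the enzyme left, so I commit to the middle between floor and one, 0.759.

7. The forecast gives 0.7, a little below mine: “I expect about 0.7, with wide uncertainty.”

8. The flask gives 0.73.

    2 substrate → homo dimer (k = 6.20 M⁻¹ min⁻¹)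
    substrate + enzyme → target + enzyme, rate k2*[substrate]*[enzyme]/(1 + ([substrate]/Km2) + ([substrate]/Ksi2)^2) (5.32 mM, 8.16 mM, k = 3.11 × 10⁵ M⁻¹ min⁻¹)
    2 enzyme → spent catalyst (k = 92800 M⁻¹ min⁻¹)

9. By 0.800 min the flask's homo dimer path has 29% of its turnover behind it and the target path 21%, while enzyme falls to 77.1% as spent catalyst forms. At 3.17 min, with 50% converted, 46.0% of the catalyst is still enzyme. At 4.00 min, with 57.0% converted, the flask's target share stands at 0.603, against the 0.518 I reckoned for 50% conversion. The same share in the west run reads 0.406 at 6.00 min.

(The runs were generated by integration with made-up constants, and the scatter is random.)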